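**Plan**

- Retrosynthetic cuts: the C8–O ester bond; then C3–C4 of the five-membered ring (made as C3=C4); then C1–C2 (allyl) and C4–C5 (isopropenyl); last the C1–C5/C5–C6 bonds around C5, the one ring carbon that (R)-carvone lacks.
- Forward order: carvone's ring (C1, C10 with its methyl, C9, C8, C7 with C11–C13, C6) is enlarged by C5 to the seven-membered ring; C11 is hydrated and C8 oxygenated; isopropenyl goes on C5 and allyl on C1; the five-membered ring closes by metathesis; the 4-coumarate is attached last.
- Enabling feature: allyl on sp2 C1 of the tetrasubstituted C1=C10 alkene and isopropenyl on the neighbouring C5 put two terminal alkenes on adjacent atoms of the seven-membered ring, so only the five-membered ring C1–C2–C3=C4–C5 can close.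
- Stereochemistry: C7 from (R)-carvone; C8 by peracid attack anti to the C7 side chain; C5 by axial protonation of a ketone enolate (cis to C7, also the stable epimer); C4 by hydrogenation of C3=C4 on the face opposite C6.

Key step: step 10

Remark: guaiane locants (C1=C10 alkene, C4 the CHMe, C5 the ring-fusion CH, C7 bearing C11, C8 the oxygenated carbon) are used for all intermediates; in the diazoacetate ring enlargement the saturated C6 methylene is assumed to migrate in preference to the alkenyl carbon, as is usual for diazoacetate (unlike diazomethane) homologations.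

**Route**

Step 1
Reactants: 1 (R)-carvone
Product: 2 ethyl (6R)-3-methyl-2-oxo-6-(prop-1-en-2-yl)cyclohept-3-ene-1-carboxylate (C1 epimers and enol form)
Conditions: N2CHCO2Et, BF3·OEt2, CH2Cl2, 0 °C → rt
Reagents that add atoms: ethyl diazoacetate, CCOC(=O)C=[N+]=[N-]
Why: Lewis-acid-promoted diazoacetate homologation of a ketone (Tiffeneau–Demjanov type), in which the saturated C6 methylene of the diazonium betaine should migrate rather than the conjugated alkenyl carbon, inserting the ester-bearing C5 between C1 and C6 without touching the enone or C7.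

Step 2
Reactants: 2 ethyl (6R)-3-methyl-2-oxo-6-(prop-1-en-2-yl)cyclohept-3-ene-1-carboxylate
Product: 3 (S)-2-methyl-5-(prop-1-en-2-yl)cyclohept-2-en-1-one
Conditions: NaCl, DMSO–H2O, 150 °C
Reagents that add atoms: none
Why: Krapcho dealkoxycarbonylation of the β-keto ester leaves C5 as a methylene and the alkene in its stable conjugated position.

Step 3
Reactants: 3 (S)-2-methyl-5-(prop-1-en-2-yl)cyclohept-2-en-1-one
Product: 4 (S)-5-(2-hydroxypropan-2-yl)-2-methylcyclohept-2-en-1-one
Conditions: 50% aq. H2SO4, 0 °C → rt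
Reagents that add atoms: water, O
Why: Markovnikov acid-catalysed hydration of the 1,1-disubstituted alkene through the tertiary C11 cation, the protonated enone alkene being inert as in the classical hydration of carvone; C7 is not involved.

Step 4
Reactants: 4 (S)-5-(2-hydroxypropan-2-yl)-2-methylcyclohept-2-en-1-one
Product: 5 (S)-2-methyl-1-(triethylsilyloxy)-5-[2-(triethylsilyloxy)propan-2-yl]cyclohepta-1,3-diene
Conditions: Et3SiOTf (2.5 equiv), Et3N, CH2Cl2, 0 °C → rt
Reagents that add atoms: triethylsilyl trifluoromethanesulfonate, CC[Si](CC)(CC)OS(=O)(=O)C(F)(F)F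
Why: Silyl dienol ether formation by soft enolisation under equilibrating conditions should give the linearly conjugated (thermodynamic) diene by loss of a C8 proton, while the tertiary alcohol is silylated at the same time.

Step 5
Reactants: 5 (S)-2-methyl-1-(triethylsilyloxy)-5-[2-(triethylsilyloxy)propan-2-yl]cyclohepta-1,3-diene
Product: 7 (4S,5S)-4-hydroxy-5-(2-hydroxypropan-2-yl)-2-methylcyclohept-2-en-1-one (guaiane C8 and C7), via tertiary silyl ether 6 (not isolated)
Conditions: mCPBA, NaHCO3, CH2Cl2, −20 °C; then HF·pyridine, THF, 0 °C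
Reagents that add atoms: 3-chloroperoxybenzoic acid (mCPBA), OOC(=O)c1cccc(Cl)c1
Why: Vinylogous Rubottom oxidation, in which the peracid attacks the γ terminus (C8=C9) of the dienol ether on the face away from the bulky C7 side chain and the epoxide collapses to the γ-hydroxy enone, setting the C8 oxygen trans to C7; HF then frees the tertiary alcohol.

Step 6
Reactants: 7 (4S,5S)-4-hydroxy-5-(2-hydroxypropan-2-yl)-2-methylcyclohept-2-en-1-one
Product: 8 (7S,8S)-acetonide enone: the C8 and C11 oxygens of 7 joined by CMe2 in a 1,3-dioxane trans-fused to the cycloheptenone at C7/C8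
Conditions: 2-methoxypropene, PPTS (cat.), CH2Cl2, 0 °C → rt
Reagents that add atoms: 2-methoxypropene, COC(C)=C
Why: Kinetic acetalisation of the trans 1,3-diol with an enol ether, whose irreversible addition should overcome the strain of the tetramethyl-1,3-dioxane.

Step 7
Reactants: 8 (7S,8S)-acetonide enone; 9 2-bromopropene
Product: 12 (5S,7S,8S)-5-(prop-1-en-2-yl) ketone: acetonide enone 8 carrying isopropenyl on C5 (α′ to the C1 carbonyl) cis to the C7 substituent, via lithium enolate 10 (not isolated), via lithium dienolate 11 (not isolated)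
Conditions: LiN(SiMe3)2 (2.3 equiv), THF–toluene, −78 °C; Pd2(dba)3 (cat.), P(t-Bu)3 (cat.), 9, −78 °C → rt; AcOH, −78 °C
Reagents that add atoms: none
Why: Palladium-catalysed α-alkenylation of a ketone enolate (oxidative addition of the alkenyl bromide to zerovalent palladium, transmetalation with the kinetic α′ enolate, reductive elimination); the product rests as its dienolate and should be protonated at C5 axially, opposite the pseudoaxial C6–H, placing isopropenyl pseudoequatorial and cis to the C7 substituent, which is also the more stable epimer.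

Step 8
Reactants: 12 (5S,7S,8S)-5-(prop-1-en-2-yl) ketone
Product: 14 (5S,7S,8S)-enol triflate: C1(OTf)=C10(Me) cycloheptene with C5 isopropenyl and the C7/C8 acetonide, via lithium enolate 13 (not isolated)
Conditions: LiBH(s-Bu)3, THF, −78 °C; then N-(5-chloropyridin-2-yl)bis(trifluoromethanesulfonyl)imide, −78 → 0 °C
Reagents that add atoms: N-(5-chloropyridin-2-yl)bis(trifluoromethanesulfonyl)imide (Comins' reagent), FC(F)(F)S(=O)(=O)N(c1ccc(Cl)cn1)S(=O)(=O)C(F)(F)F
Why: Conjugate reduction of the enone by the bulky borohydride (the carbonyl is flanked by two substituted carbons) gives the C1=C10 enolate regiospecifically, and O-sulfonylation fixes the tetrasubstituted alkene as its enol triflate while C5 stays untouched at low temperature.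

Step 9
Reactants: 14 (5S,7S,8S)-enol triflate; 15 allyltributylstannane
Product: 16 (5S,7S,8S)-triene: 1-allyl-5-isopropenyl-10-methylcyclohept-1(10)-ene with the C7/C8 acetonide
Conditions: Pd(PPh3)4 (cat.), LiCl, THF, 65 °C
Reagents that add atoms: none
Why: Stille coupling of the enol triflate with the allylstannane (oxidative addition, allyl transfer from tin, reductive elimination) forms C1–C2 with the alkene held at C1=C10.

Step 10
Reactants: 16 (5S,7S,8S)-triene
Product: 17 (5S,7S,8S)-guaia-1(10),3-diene-8,11-diol acetonide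
Conditions: second-generation Grubbs catalyst RuCl2(=CHPh)(PCy3)(H2IMes) (5 mol %), 1,4-benzoquinone (10 mol %), CH2Cl2 (0.005 M), 40 °C
Reagents that add atoms: none
Why: The ruthenium benzylidene exchanges with the monosubstituted allyl alkene to give an alkylidene at C3, which adds to the 1,1-disubstituted isopropenyl alkene and, by cycloreversion of the ruthenacyclobutane, releases the cyclopentene and a ruthenium methylidene, ethylene escaping (ring-closing olefin metathesis, Chauvin mechanism). The closest known reaction type is ring-closing metathesis of 1,6-dienes with one 1,1-disubstituted alkene to 1-methylcyclopentenes using N-heterocyclic-carbene ruthenium catalysts. The five-membered ring closes by joining C3 to C4 across the C2–C1–C5 tether, the new alkene lying inside the ring. No stereocentre is formed, and C5 keeps its configuration because the medium is neither acidic nor basic. The step needs site selectivity for the two terminal alkenes over C1=C10, which is secured because the tetrasubstituted ring alkene cannot enter a metallacycle at a useful rate, while high dilution disfavours cross-metathesis and benzoquinone suppresses ruthenium hydride migration of the skipped diene.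

Step 11
Reactants: 17 (5S,7S,8S)-guaia-1(10),3-diene-8,11-diol acetonide
Product: 18 (4S,5S,7S,8S)-guai-1(10)-ene-8,11-diol acetonide
Conditions: H2 (4 atm), RhCl(PPh3)3 (cat.), benzene–EtOH, 40 °C
Reagents that add atoms: none
Why: Homogeneous hydrogenation with RhCl(PPh3)3 reduces the trisubstituted cyclopentene but not the tetrasubstituted C1=C10 alkene and does not migrate double bonds; syn delivery on the H5 face, opposite C6 and the C7 side chain, should set C4 with its methyl cis to C6.

Step 12
Reactants: 18 (4S,5S,7S,8S)-guai-1(10)-ene-8,11-diol acetonide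
Product: 19 (4S,5S,7S,8S)-guai-1(10)-ene-8,11-diol
Conditions: AcOH–THF–H2O (3:1:1), 40 °C
Reagents that add atoms: none
Why: Acid-catalysed acetal hydrolysis of the strained acetonide under conditions too mild to ionise the tertiary alcohol or shift the tetrasubstituted alkene.

Step 13
Reactants: 20 4-coumaric acid
Product: 22 (E)-3-[4-(tert-butyldimethylsilyloxy)phenyl]prop-2-enoic acid, via bis-silyl derivative 21 (not isolated)
Conditions: TBSCl (2.4 equiv), imidazole, DMF, rt; then AcOH–THF–H2O, rt
Reagents that add atoms: tert-butyldimethylsilyl chloride, CC(C)(C)[Si](C)(C)Cl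
Why: Silylation of phenol and acid followed by selective hydrolysis of the labile silyl ester leaves the phenol protected for the acylation.

Step 14
Reactants: 19 (4S,5S,7S,8S)-guai-1(10)-ene-8,11-diol; 22 (E)-3-[4-(tert-butyldimethylsilyloxy)phenyl]prop-2-enoic acid
Product: 23 (4S,5S,7S,8S)-11-hydroxyguai-1(10)-en-8-yl (E)-3-[4-(tert-butyldimethylsilyloxy)phenyl]prop-2-enoate
Conditions: DCC, DMAP, CH2Cl2, 0 °C → rt
Reagents that add atoms: none
Why: Steglich esterification acylates the secondary C8 alcohol with retention, while the tertiary C11 alcohol does not react under these conditions.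

Step 15
Reactants: 23 (4S,5S,7S,8S)-11-hydroxyguai-1(10)-en-8-yl (E)-3-[4-(tert-butyldimethylsilyloxy)phenyl]prop-2-enoate
Product: 24 (4S,5S,7S,8S)-11-hydroxyguai-1(10)-en-8-yl (E)-3-(4-hydroxyphenyl)prop-2-enoate
Conditions: Bu4NF, AcOH, THF, 0 °C
Reagents that add atoms: none
Why: Fluoride-induced cleavage of the aryl silyl ether, buffered with acetic acid so that the cinnamate ester and its E geometry are preserved.

**Compound list**

1 | (R)-carvone | CC1=CC[C@H](CC1=O)C(C)=C | starting material
2 | ethyl (6R)-3-methyl-2-oxo-6-(prop-1-en-2-yl)cyclohept-3-ene-1-carboxylate (C1 epimers and enol form) | CC1=CC[C@H](CC(C(=O)OCC)C1=O)C(C)=C | intermediate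
3 | (S)-2-methyl-5-(prop-1-en-2-yl)cyclohept-2-en-1-one | CC1=CC[C@H](CCC1=O)C(C)=C | intermediate
4 | (S)-5-(2-hydroxypropan-2-yl)-2-methylcyclohept-2-en-1-one | CC1=CC[C@H](CCC1=O)C(C)(C)O | intermediate
5 | (S)-2-methyl-1-(triethylsilyloxy)-5-[2-(triethylsilyloxy)propan-2-yl]cyclohepta-1,3-diene | CC1=C(O[Si](CC)(CC)CC)CC[C@@H](C=C1)C(C)(C)O[Si](CC)(CC)CC | intermediate
6 | (4S,5S)-4-hydroxy-2-methyl-5-[2-(triethylsilyloxy)propan-2-yl]cyclohept-2-en-1-one | CC1=C[C@H](O)[C@H](CCC1=O)C(C)(C)O[Si](CC)(CC)CC | intermediate
7 | (4S,5S)-4-hydroxy-5-(2-hydroxypropan-2-yl)-2-methylcyclohept-2-en-1-one | CC1=C[C@H](O)[C@H](CCC1=O)C(C)(C)O | intermediate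
8 | (7S,8S)-acetonide enone (C8–O and C11–O joined by CMe2, trans-fused 1,3-dioxane) | CC1=C[C@@H]2OC(C)(C)OC(C)(C)[C@H]2CCC1=O | intermediate
9 | 2-bromopropene | CC(Br)=C | starting material
10 | lithium C1/C5 enolate of 8 | CC1=C[C@@H]2OC(C)(C)OC(C)(C)[C@H]2CC=C1[O-].[Li+] | intermediate
11 | lithium dienolate of the 5-isopropenyl ketone | CC1=C[C@@H]2OC(C)(C)OC(C)(C)[C@H]2CC(C(C)=C)=C1[O-].[Li+] | intermediate
12 | (5S,7S,8S)-5-(prop-1-en-2-yl) acetonide enone | CC1=C[C@@H]2OC(C)(C)OC(C)(C)[C@H]2C[C@@H](C(C)=C)C1=O | intermediate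
13 | lithium C1/C10 enolate from conjugate reduction of 12 | CC1=C([O-])[C@H](C(C)=C)C[C@H]2[C@H](C1)OC(C)(C)OC2(C)C.[Li+] | intermediate
14 | (5S,7S,8S)-C1 enol triflate (C1=C10) with C5 isopropenyl and C7/C8 acetonide | CC1=C(OS(=O)(=O)C(F)(F)F)[C@H](C(C)=C)C[C@H]2[C@H](C1)OC(C)(C)OC2(C)C | intermediate
15 | allyltributylstannane | C=CC[Sn](CCCC)(CCCC)CCCC | starting material
16 | (5S,7S,8S)-1-allyl-5-isopropenyl-10-methylcyclohept-1(10)-ene 8,11-acetonide (triene) | CC1=C(CC=C)[C@H](C(C)=C)C[C@H]2[C@H](C1)OC(C)(C)OC2(C)C | intermediate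
17 | (5S,7S,8S)-guaia-1(10),3-diene-8,11-diol acetonide | CC1=C2CC=C(C)[C@@H]2C[C@H]3[C@H](C1)OC(C)(C)OC3(C)C | intermediate
18 | (4S,5S,7S,8S)-guai-1(10)-ene-8,11-diol acetonide | CC1=C2CC[C@H](C)[C@@H]2C[C@H]3[C@H](C1)OC(C)(C)OC3(C)C | intermediate
19 | (4S,5S,7S,8S)-guai-1(10)-ene-8,11-diol | CC1=C2CC[C@H](C)[C@@H]2C[C@H](C(C)(C)O)[C@@H](O)C1 | intermediate
20 | 4-coumaric acid | OC(=O)/C=C/c1ccc(O)cc1 | starting material
21 | tert-butyldimethylsilyl (E)-3-[4-(tert-butyldimethylsilyloxy)phenyl]prop-2-enoate | CC(C)(C)[Si](C)(C)OC(=O)/C=C/c1ccc(O[Si](C)(C)C(C)(C)C)cc1 | intermediate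
22 | (E)-3-[4-(tert-butyldimethylsilyloxy)phenyl]prop-2-enoic acid | OC(=O)/C=C/c1ccc(O[Si](C)(C)C(C)(C)C)cc1 | intermediate
23 | (4S,5S,7S,8S)-11-hydroxyguai-1(10)-en-8-yl (E)-3-[4-(tert-butyldimethylsilyloxy)phenyl]prop-2-enoate | CC1=C2CC[C@H](C)[C@@H]2C[C@H](C(C)(C)O)[C@@H](OC(=O)/C=C/c2ccc(O[Si](C)(C)C(C)(C)C)cc2)C1 | intermediate
24 | (4S,5S,7S,8S)-11-hydroxyguai-1(10)-en-8-yl (E)-3-(4-hydroxyphenyl)prop-2-enoate (CNP0403230.1) | CC1=C2CC[C@H](C)[C@@H]2C[C@H](C(C)(C)O)[C@@H](OC(=O)/C=C/c2ccc(O)cc2)C1 | target

**Count and risks**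

Total steps: 15. Longest linear sequence: 14 (steps 1–12, 14, 15); step 13 prepares the acid partner.

Steps most likely to fail:

1. Step 5 (together with the enolisation in step 4). Regiocontrol may be lost if enolisation goes toward C5 instead of C8, or if the peracid attacks the silyloxy-bearing C1=C10 bond and hydroxylates C10. Fallback, setting out from 4: the tertiary alcohol alone is silylated (Et3SiOTf, 2,6-lutidine, CH2Cl2, −78 °C) to give (S)-2-methyl-5-[2-(triethylsilyloxy)propan-2-yl]cyclohept-2-en-1-one F1. Equilibration to the extended potassium dienolate (KOt-Bu, t-BuOH–THF) and kinetic α-protonation with cold aqueous AcOH should give the deconjugated ketone (5S)-2-methyl-5-[2-(triethylsilyloxy)propan-2-yl]cyclohept-3-en-1-one F2. mCPBA then epoxidises the isolated C8=C9 alkene anti to the C7 side chain to give the 3,4-epoxy ketone F3. DBU opens the epoxide by β-elimination from C10 to give 6, and HF·pyridine brings the route back at 7. The epoxide fixes the oxygen at C8 unambiguously.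

2. Step 7. The new alkene may drift into conjugation with the ketone, a second alkenylation may occur, or protonation at C5 may be poorly stereoselective. Fallback, setting out from 8: the kinetic enolate (LiN(i-Pr)2, THF, −78 °C) is transmetalated with ZnCl2 and added to acetone to give the 5-(2-hydroxypropan-2-yl) aldol adduct F4. Mesylation and elimination (MsCl, Et3N; DBU) give the 5-(propan-2-ylidene) dienone F5. LiN(i-Pr)2 then removes a methyl proton of the isopropylidene group to form dienolate 11, and protonation with AcOH at −78 °C returns the route at 12.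

3. Step 11. Hydrogen uptake at the hindered trisubstituted alkene may be slow, C1=C10 may be reduced or migrate, or facial selectivity at C4 may be poor. Fallback, setting out from 17: hydroboration of the trisubstituted alkene (BH3·SMe2, 1 equiv, THF, 0 °C) and oxidation (NaOH, H2O2) should give the (3R,4R,5S,7S,8S)-3-hydroxyguai-1(10)-ene acetonide F6, with H4 again delivered on the H5 face. The alcohol is converted into its S-methyl xanthate F7 (NaH, CS2, MeI) and deoxygenated by the Barton–McCombie reaction (Bu3SnH, AIBN, toluene, 80 °C), returning at 18.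

**Further compounds**

F1 | step 5 | (S)-2-methyl-5-[2-(triethylsilyloxy)propan-2-yl]cyclohept-2-en-1-one | CC1=CC[C@H](CCC1=O)C(C)(C)O[Si](CC)(CC)CC
F2 | step 5 | (5S)-2-methyl-5-[2-(triethylsilyloxy)propan-2-yl]cyclohept-3-en-1-one (C2 epimers) | CC1C=C[C@H](CCC1=O)C(C)(C)O[Si](CC)(CC)CC
F3 | step 5 | 3,4-epoxy ketone from F2 (epoxide oxygen anti to the C7 side chain; guaiane C8,C9 epoxide) | CC1[C@@H]2O[C@@H]2[C@H](CCC1=O)C(C)(C)O[Si](CC)(CC)CC
F4 | step 7 | 5-(2-hydroxypropan-2-yl) aldol adduct of acetonide enone 8 (C5 epimers) | CC1=C[C@@H]2OC(C)(C)OC(C)(C)[C@H]2CC(C(C)(C)O)C1=O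
F5 | step 7 | 5-(propan-2-ylidene) dienone from F4 | CC1=C[C@@H]2OC(C)(C)OC(C)(C)[C@H]2CC(=C(C)C)C1=O
F6 | step 11 | (3R,4R,5S,7S,8S)-3-hydroxyguai-1(10)-ene-8,11-diol acetonide | CC1=C2C[C@@H](O)[C@H](C)[C@@H]2C[C@H]3[C@H](C1)OC(C)(C)OC3(C)C
F7 | step 11 | O-(guai-1(10)-en-3-yl) S-methyl xanthate of F6 | CC1=C2C[C@@H](OC(=S)SC)[C@H](C)[C@@H]2C[C@H]3[C@H](C1)OC(C)(C)OC3(C)C
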